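Retrosynthesis (labdane numbering): cut C12–C13, so that the butenolide arrives intact from 3-bromofuran-2(5H)-one. Raise C3, C17 and C19 to the carbonyl level, then cut C9–C10 (ring B) and C4–C5 (ring A) in one radical event. The open chain is cut at C3–C4 (aldol), C1–C2 (Claisen), C5–C10 (Grignard), C8=C9 (olefination) and C7–C8 (alkylation).
Enabling feature: C4, C10 and C8 are the branch carbons of a head-to-tail 1,5-diene pattern. On the trans-decalin (rings A and B) every substituent except C19 and C20 is equatorial, and C3, C19 and C17 are all oxygenated. With C3/C19 carried as a β-keto ester and C17 as an enoate ester, the radical centres C4, C10 and C8 become electrophilic, nucleophilic and electrophilic in turn.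
Forward: the chain is grown from C8 outwards. The cascade closes ring A and then ring B, which is the last ring closed. One hydride reduction turns the three helper carbonyls into the three hydroxyl groups, and hydroboration/cross-coupling attaches the ready-made butenolide ring.
Stereochemistry: the absolute sense comes from the (+)-8-phenylmenthyl ester on C19, which shields one face of the C4 radical. C5, C10 and C9 follow from the E and Z alkene geometries in a chair–chair array. C8 is set by equilibration to the equatorial ester, and C3 by axial hydride delivery.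

Key step: step 10

Assumption: the facial bias of the 8-phenylmenthyl ester is taken from the aryl-shielding model (ester C=O s-cis to the C4–C3 bond, phenyl ring stacked on the planar radical). Should the other face react, (−)-8-phenylmenthol would be used in step 6 with no other change.

Step 1
Reactants: 1 methyl bis(2,2,2-trifluoroethyl)phosphonoacetate; 2 2-(2-bromoethyl)-1,3-dioxolane
Product: 3 methyl 2-[bis(2,2,2-trifluoroethoxy)phosphoryl]-4-(1,3-dioxolan-2-yl)butanoate (racemic)
Conditions: Cs2CO3, DMF, 60 °C
Reagents that add atoms: none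
Why: SN2 C-alkylation of a stabilised phosphonoacetate carbanion (malonate-type alkylation) by a primary bromide forms C7–C8 and should stop at monoalkylation for steric reasons; the new centre is racemic and is lost in step 2.

Step 2
Reactants: 3 alkylated phosphonate; 4 acrolein
Product: 6 methyl (2Z)-2-[2-(1,3-dioxolan-2-yl)ethyl]penta-2,4-dienoate, via potassium phosphonate carbanion 5 (not isolated)
Conditions: KN(SiMe3)2, 18-crown-6, THF, −78 °C; then 4
Reagents that add atoms: none
Why: Still–Gennari olefination, in which fast irreversible collapse of the kinetically favoured adduct of the electron-poor phosphonate places the vinyl group (C11) cis to the ester and trans to C7, the geometry that step 10 needs.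

Step 3
Reactants: 6 Z-dienoate acetal
Product: 7 methyl (2Z)-2-(3-oxopropyl)penta-2,4-dienoate
Conditions: 2 M HCl, THF, rt
Reagents that add atoms: water, O
Why: Acid-catalysed acetal hydrolysis frees the C5 aldehyde under conditions that leave the cross-conjugated ester and its geometry untouched.

Step 4
Reactants: 7 aldehyde; 8 isopropenylmagnesium bromide
Product: 9 methyl (2Z)-2-(3-hydroxy-4-methylpent-4-en-1-yl)penta-2,4-dienoate (racemic carbinol)
Conditions: THF, −78 °C; cold aq NH4Cl quench; used at once
Reagents that add atoms: none
Why: Grignard 1,2-addition, for which the aldehyde is far more electrophilic at low temperature than the α-branched conjugated ester; the cold quench forestalls δ-lactonisation of the alkoxide onto C17, and the racemic carbinol centre is erased in step 5.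

Step 5
Reactants: 9 allylic alcohol; 10 ethyl vinyl ether
Product: 12 methyl (2Z)-2-[(3E)-4-methyl-7-oxohept-3-en-1-yl]penta-2,4-dienoate, via allyl vinyl ether 11 (not isolated)
Conditions: Hg(OAc)2 (cat.), 10 as solvent, reflux; evaporate; toluene, 120 °C, sealed tube
Reagents that add atoms: none
Why: Vinyl ether exchange followed by the aliphatic Claisen rearrangement, whose chair transition state with the C6 chain equatorial sets the E geometry of C5=C10 and delivers C2 and C3 as the aldehyde; the Z-dienoate has C7 trans to the vinyl group and so has no 1,5-hydrogen shift open to it.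

Step 6
Reactants: 13 (+)-8-phenylmenthol, (1S,2R,5S)-5-methyl-2-(2-phenylpropan-2-yl)cyclohexan-1-ol; 14 propanoyl chloride
Product: 15 (1S,2R,5S)-5-methyl-2-(2-phenylpropan-2-yl)cyclohexyl propanoate
Conditions: Et3N, DMAP (cat.), CH2Cl2, 0 °C to rt
Reagents that add atoms: none
Why: DMAP-catalysed O-acylation of a hindered secondary alcohol installs the auxiliary without touching its stereocentres.

Step 7
Reactants: 15 auxiliary propanoate; 12 aldehyde
Product: 17 (+)-8-phenylmenthyl (6E,10Z)-3-hydroxy-10-(methoxycarbonyl)-2,6-dimethyltrideca-6,10,12-trienoate (mixture at C3 and C4), via lithium enolate 16 (not isolated)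
Conditions: LiN(i-Pr)2, THF, −78 °C; then 12; AcOH quench at −78 °C
Reagents that add atoms: none
Why: Lithium enolate aldol addition is much faster at −78 °C than conjugate addition to the hindered dienoate; the configurations formed at C3 and C4 do not matter, because C3 is oxidised in step 8 and C4 becomes a planar radical in step 10.

Step 8
Reactants: 17 aldol adduct
Product: 18 (+)-8-phenylmenthyl (6E,10Z)-10-(methoxycarbonyl)-2,6-dimethyl-3-oxotrideca-6,10,12-trienoate (C4 labile)
Conditions: Dess–Martin periodinane, CH2Cl2, rt
Reagents that add atoms: none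
Why: Dess–Martin oxidation converts the secondary alcohol into the β-keto ester under neutral conditions that leave all three alkene units alone.

Step 9
Reactants: 18 β-keto ester
Product: 19 (+)-8-phenylmenthyl (6E,10Z)-2-bromo-10-(methoxycarbonyl)-2,6-dimethyl-3-oxotrideca-6,10,12-trienoate (both C4 epimers)
Conditions: NBS, Mg(ClO4)2 (cat.), MeCN, 0 °C
Reagents that add atoms: N-bromosuccinimide, O=C1CCC(=O)N1Br
Why: Lewis acid-promoted enolisation and electrophilic α-bromination of a 1,3-dicarbonyl compound is faster at the magnesium-bound enol than at the isolated trisubstituted alkene or the electron-poor diene; both C4 epimers give the same radical.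

Step 10
Reactants: 19 bromo β-keto ester triene
Product: 20 19-[(+)-8-phenylmenthyl] 17-methyl 3-oxo-13,14,15,16-tetranor-ent-labd-11-ene-17,19-dioate, C8 epimer mixture (trans-decalin; C19 ester axial and syn to C20; C9 vinyl equatorial)
Conditions: (Me3Si)3SiH (1.2 equiv, syringe pump), Et3B (0.2 equiv), air, toluene (0.005 M), 0 °C to rt
Reagents that add atoms: none
Why: Bromine abstraction by the silyl radical gives the planar, electrophilic C4 radical, which adds 6-endo-trig to C5 of the electron-rich C5=C10 alkene (ring A); the nucleophilic tertiary C10 radical then adds 6-endo-trig to C9, the β-carbon of the C8=C9 enoate (ring B, closed last), and the electrophilic C8 radical takes hydrogen from the silane to carry the chain. The closest known reaction types are the oxidative 6-endo/6-endo radical bicyclisation of α-methyl β-keto ester polyenes, radical polyene cascades with an acceptor alkene inside the chain, and the halogen-abstraction (Giese-type) reductive cascade. Both closures run through a chair–chair array, in which the E C5=C10 alkene gives the trans ring fusion (C5-H anti to C20) and the Z enoate, with C11 trans to C7, puts the vinyl group equatorial at C9. At C4 the unchelated radical keeps the C3 carbonyl turned away from the ester, so the flat ester takes the axial site syn to C20 and the methyl group the equatorial one, while the phenyl ring of the auxiliary covers one face and thereby fixes the absolute sense of C4 and, through the chairs, of C5, C10 and C9. C8 is formed without control and is corrected in step 11. The step needs 6-endo over 5-exo closure and cyclisation faster than hydrogen transfer: attack at the less substituted C5 and at the polarity-matched C9 (fully substituted C8 blocked) secures the first, and high dilution with slow silane addition secures the second.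

Step 11
Reactants: 20 keto diester (C8 mixture)
Product: 21 the same keto diester as the single C8 epimer with the C17 ester equatorial (C8-H axial, syn to C20)
Conditions: KOt-Bu (20 mol %), t-BuOH/THF, 40 °C
Reagents that add atoms: none
Why: Base-mediated epimerisation of an ester α-centre under thermodynamic control should drain the mixture to the equatorial ester trans to the C9 vinyl group, since the axial C8 ester clashes 1,3-diaxially with C20; the bulky alkoxide should not add to the hindered C3 carbonyl, so ring A should not open by retro-Claisen cleavage.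

Step 12
Reactants: 21 keto diester
Product: 22 13,14,15,16-tetranor-ent-labd-11-ene-3,17,19-triol (3-OH equatorial; C19 CH2OH axial; C17 CH2OH and C9 vinyl equatorial)
Conditions: LiAlH4, THF, 0 °C to reflux; aqueous work-up
Reagents that add atoms: none
Why: Global LiAlH4 reduction, in which axial hydride delivery to C3 from the face that carries only axial hydrogens (C1, C5) gives the equatorial alcohol; both esters fall to primary alcohols (C19 helped by the neighbouring C3 alkoxyaluminate) and the auxiliary is released for recovery.

Step 13
Reactants: 22 triol; 23 3-bromofuran-2(5H)-one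
Product: 25 14-deoxy-17-hydroxyandrographolide (target), via B-alkyl-9-BBN tris(borinate) 24 (not isolated)
Conditions: 9-BBN (5 equiv), THF, rt to 50 °C; then 23, PdCl2(dppf) (10 mol %), AsPh3, Cs2CO3, DMF/H2O, rt
Reagents that add atoms: none
Why: Anti-Markovnikov hydroboration of the monosubstituted alkene followed by B-alkyl Suzuki–Miyaura coupling with an α-bromo enoate, as known for α-halo enones; the extra 9-BBN only masks the three hydroxyl groups as borinates that hydrolyse in the aqueous medium, no stereocentre is touched, and the butenolide ring arrives intact.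

Compound list
1 | methyl bis(2,2,2-trifluoroethyl)phosphonoacetate | COC(=O)CP(=O)(OCC(F)(F)F)OCC(F)(F)F | starting material
2 | 2-(2-bromoethyl)-1,3-dioxolane | BrCCC1OCCO1 | starting material
3 | methyl 2-[bis(2,2,2-trifluoroethoxy)phosphoryl]-4-(1,3-dioxolan-2-yl)butanoate (racemic) | COC(=O)C(CCC1OCCO1)P(=O)(OCC(F)(F)F)OCC(F)(F)F | intermediate
4 | acrolein | C=CC=O | starting material
5 | potassium carbanion of 3 | [K+].COC(=O)[C-](CCC1OCCO1)P(=O)(OCC(F)(F)F)OCC(F)(F)F | intermediate
6 | methyl (2Z)-2-[2-(1,3-dioxolan-2-yl)ethyl]penta-2,4-dienoate | C=C/C=C(C(=O)OC)/CCC1OCCO1 | intermediate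
7 | methyl (2Z)-2-(3-oxopropyl)penta-2,4-dienoate | C=C/C=C(C(=O)OC)/CCC=O | intermediate
8 | isopropenylmagnesium bromide | CC(=C)[Mg]Br | starting material
9 | methyl (2Z)-2-(3-hydroxy-4-methylpent-4-en-1-yl)penta-2,4-dienoate (racemic) | C=C/C=C(C(=O)OC)/CCC(O)C(C)=C | intermediate
10 | ethyl vinyl ether | C=COCC | starting material
11 | O-vinyl ether of 9 | C=C/C=C(C(=O)OC)/CCC(OC=C)C(C)=C | intermediate
12 | methyl (2Z)-2-[(3E)-4-methyl-7-oxohept-3-en-1-yl]penta-2,4-dienoate | C=C/C=C(C(=O)OC)/CC/C=C(C)/CCC=O | intermediate
13 | (+)-8-phenylmenthol, (1S,2R,5S) | CC(C)(c1ccccc1)[C@H]1CC[C@H](C)C[C@@H]1O | starting material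
14 | propanoyl chloride | CCC(=O)Cl | starting material
15 | (+)-8-phenylmenthyl propanoate | CC(C)(c1ccccc1)[C@H]1CC[C@H](C)C[C@@H]1OC(=O)CC | intermediate
16 | lithium enolate of 15 | CC(C)(c1ccccc1)[C@H]1CC[C@H](C)C[C@@H]1OC([O-])=CC.[Li+] | intermediate
17 | aldol adduct (mixture at C3, C4) | CC(C)(c1ccccc1)[C@H]1CC[C@H](C)C[C@@H]1OC(=O)C(C)C(O)CC/C(C)=C/CC/C(C(=O)OC)=C/C=C | intermediate
18 | β-keto ester (C4 labile) | CC(C)(c1ccccc1)[C@H]1CC[C@H](C)C[C@@H]1OC(=O)C(C)C(=O)CC/C(C)=C/CC/C(C(=O)OC)=C/C=C | intermediate
19 | α-bromo β-keto ester (both C4 epimers) | CC(C)(c1ccccc1)[C@H]1CC[C@H](C)C[C@@H]1OC(=O)C(C)(Br)C(=O)CC/C(C)=C/CC/C(C(=O)OC)=C/C=C | intermediate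
20 | bicyclic keto diester, C8 epimer mixture | CC(C)(c1ccccc1)[C@H]1CC[C@H](C)C[C@@H]1OC(=O)[C@@]2(C)[C@H]3CCC(C(=O)OC)[C@@H](C=C)[C@]3(C)CCC2=O | intermediate
21 | bicyclic keto diester, C17 ester equatorial | CC(C)(c1ccccc1)[C@H]1CC[C@H](C)C[C@@H]1OC(=O)[C@@]2(C)[C@H]3CC[C@H](C(=O)OC)[C@@H](C=C)[C@]3(C)CCC2=O | intermediate
22 | vinyl triol | C[C@]1(CO)[C@H]2CC[C@H](CO)[C@@H](C=C)[C@]2(C)CC[C@H]1O | intermediate
23 | 3-bromofuran-2(5H)-one | BrC1=CCOC1=O | starting material
24 | C12 B-alkyl-9-BBN with the three hydroxyls as 9-BBN borinates | C[C@]1(COB3C4CCCC3CCC4)[C@H]2CC[C@H](COB3C4CCCC3CCC4)[C@@H](CCB3C4CCCC3CCC4)[C@]2(C)CC[C@H]1OB3C4CCCC3CCC4 | intermediate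
25 | 14-deoxy-17-hydroxyandrographolide | C[C@]1(CO)[C@H]2CC[C@H](CO)[C@@H](CCC3=CCOC3=O)[C@]2(C)CC[C@H]1O | target

Total steps: 13. Longest linear sequence: 12 (steps 1–5 and 7–13; step 6 is a one-step branch).

Steps most likely to fail

Step 10. Three processes may spoil the cascade:
- hydrogen transfer to the C4 or C10 radical may outrun ring closure;
- the Z geometry of the dienoate may erode by reversible silyl radical addition;
- facial shielding by the auxiliary may be incomplete, in which case the diastereomers would be separated by chromatography.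

The fallback sets out from 19 and runs the cascade in the atom-transfer mode with no hydride donor at all (Et3B/air, or (Bu3Sn)2 with irradiation, in benzene). The C8 radical then takes bromine from a second molecule of 19 and gives the 8-bromo keto diester F1. Zinc in acetic acid (Reformatsky-type zinc enolate, then protonation) removes the bromine, and the route is rejoined at 20.

Step 13. Transmetalation may be slow in the boron-rich medium, the bromobutenolide may suffer base-induced opening or γ-deprotonation, and β-hydride elimination may compete. The fallback forms C12–C13 by enolate alkylation instead of cross-coupling. It sets out from 22, which is silylated (Et3SiOTf, 2,6-lutidine) to the tris(triethylsilyl) ether F2. Hydroboration and oxidation (9-BBN, then NaBO3) give the C12 alcohol F3, and Appel-type iodination (I2, PPh3, imidazole) gives the iodide F4. The lithium enolate of commercial 3-(phenylsulfanyl)oxolan-2-one is alkylated with F4 to the sulfanyl lactone F5. Oxidation with mCPBA gives the sulfoxide F6, and thermolysis in toluene gives the silylated butenolide F7 by syn-elimination into the ring. Dilute HCl in THF removes the silyl groups, and the route is rejoined at 25.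

Step 11. Alkoxide-induced retro-Claisen cleavage of C3–C4 may compete, or the equilibration may stay incomplete. The fallback removes the ketone before any base is applied. It sets out from 20, which NaBH4 in MeOH reduces to the 3-hydroxy diester F8 (equatorial alcohol, C8 mixture). NaOMe in refluxing MeOH then equilibrates C8 to the equatorial ester F9, and LiAlH4 reduces both esters, so that the route is rejoined at 22.

Further compounds
F1 | step 10 | 8-bromo keto diester (C8 unassigned) | CC(C)(c1ccccc1)[C@H]1CC[C@H](C)C[C@@H]1OC(=O)[C@@]2(C)[C@H]3CCC(Br)(C(=O)OC)[C@@H](C=C)[C@]3(C)CCC2=O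
F2 | step 13 | tris(triethylsilyl) ether of 22 | C[C@]1(CO[Si](CC)(CC)CC)[C@H]2CC[C@H](CO[Si](CC)(CC)CC)[C@@H](C=C)[C@]2(C)CC[C@H]1O[Si](CC)(CC)CC
F3 | step 13 | C12 primary alcohol | C[C@]1(CO[Si](CC)(CC)CC)[C@H]2CC[C@H](CO[Si](CC)(CC)CC)[C@@H](CCO)[C@]2(C)CC[C@H]1O[Si](CC)(CC)CC
F4 | step 13 | C12 iodide | C[C@]1(CO[Si](CC)(CC)CC)[C@H]2CC[C@H](CO[Si](CC)(CC)CC)[C@@H](CCI)[C@]2(C)CC[C@H]1O[Si](CC)(CC)CC
F5 | step 13 | α-alkyl-α-phenylsulfanyl lactone (C13 mixture) | C[C@]1(CO[Si](CC)(CC)CC)[C@H]2CC[C@H](CO[Si](CC)(CC)CC)[C@@H](CCC3(Sc4ccccc4)CCOC3=O)[C@]2(C)CC[C@H]1O[Si](CC)(CC)CC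
F6 | step 13 | sulfoxide of F5 | C[C@]1(CO[Si](CC)(CC)CC)[C@H]2CC[C@H](CO[Si](CC)(CC)CC)[C@@H](CCC3(S(=O)c4ccccc4)CCOC3=O)[C@]2(C)CC[C@H]1O[Si](CC)(CC)CC
F7 | step 13 | tris(triethylsilyl) ether of 25 | C[C@]1(CO[Si](CC)(CC)CC)[C@H]2CC[C@H](CO[Si](CC)(CC)CC)[C@@H](CCC3=CCOC3=O)[C@]2(C)CC[C@H]1O[Si](CC)(CC)CC
F8 | step 11 | 3-hydroxy diester, C8 mixture | CC(C)(c1ccccc1)[C@H]1CC[C@H](C)C[C@@H]1OC(=O)[C@@]2(C)[C@H]3CCC(C(=O)OC)[C@@H](C=C)[C@]3(C)CC[C@H]2O
F9 | step 11 | 3-hydroxy diester, C17 ester equatorial | CC(C)(c1ccccc1)[C@H]1CC[C@H](C)C[C@@H]1OC(=O)[C@@]2(C)[C@H]3CC[C@H](C(=O)OC)[C@@H](C=C)[C@]3(C)CC[C@H]2O
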